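## Structural features

Lespeflorin B1 (21) is a 2,3-trans dihydroflavonol: a chroman-4-one in which the benzo ring A (C4a to C8a) is fused to the oxygen heterocycle ring C (O1, C2, C3, C4), with a para-hydroxyphenyl ring B on C2. Its only stereocentres are the benzylic ether carbon C2 and the carbinol carbon C3; they are adjacent, both R and trans, and C3 lies alpha to the C4 ketone. Ring A is a 1,2,4,5-tetrasubstituted benzene with a prenyl group at C6 next to the C7 phenol and hydrogen at C5 and C8; ring B repeats the ortho-prenyl phenol motif at C3'/C4'. The fragile points are several: ortho-prenyl phenols close to 2,2-dimethylchromans under acid, the trisubstituted alkenes react with electrophilic oxidants and halogen sources, C3 can epimerise by enolisation, C2 can be lost by base-induced opening of ring C, and the ketol is easily dehydrogenated to a flavonol. The real difficulty is the ring A pattern, because prenylation of a 7-hydroxychromanone does not reliably distinguish C6 from C8, and it must be solved without disturbing C2 and C3. The plan exploits the fact that the C4a=C8a bond of ring A is also the enol-ether alkene of a ring C 2,3-dihydro-4H-pyran-4-one. The remaining carbons C5, C6, C7 and C8, with their substituents (H, prenyl, O, H), are the four carbons of a 1-methoxy-2-prenyl-3-silyloxybutadiene, so ring A can be built last with the prenyl group at C6 by construction.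

## Logic of the disconnections

21 to 20: the two O–Si bonds at O3 and O4' are cut. Silyl ethers are chosen because fluoride removes them without protic acid, so the two ortho-prenyl phenols are never exposed to conditions that close chromans. The forward step must cleave an aryl and a secondary alkyl silyl ether under near-neutral conditions that leave the ketol alone.

20 to 11 and 17: the C4a–C5 and C8–C8a bonds of ring A are cut. This removes the whole benzene ring, its prenyl group and its phenol in one convergent step and turns the C6/C8 problem into the regiochemistry of a cycloaddition. The forward step demands that 17 add to a weakly electrophilic push–pull alkene in the right orientation, that methanol, the silyl group and HBr then leave in a controlled order, and that C2 and C3 survive.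

11 to 10: the C5–Br bond (pyranone numbering) is cut. Bromine serves only as an activating and leaving group, so it is put on last. The forward bromination must select the enol-ether carbon over the prenyl alkene and ring B.

10 to 9 to 7: the O3–Si bond and then the C3–O bond are cut. Introducing the oxygen on the enolate of 7 lets the C2 aryl group direct it trans, so no cis adduct has to be equilibrated afterwards. The simplification is that 7 has a single stereocentre. The forward oxidation must be trans-selective, must spare the prenyl alkene, and the enolate must not open ring C.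

7 to 4 and 5: the C2–C3 and O1–C6 bonds of the pyranone are cut (hetero-Diels–Alder transform). Catalytic enantioselective versions with aryl aldehydes are secure and 5 is commercial. The catalyst must deliver the diene terminus to the Si face of the aldehyde.

4 to 3 to 1 and 2: the O–Si bond and then the aryl C3–CH2 bond are cut. This leads to two cheap commercial materials. The forward alkylation must occur at the ring carbon ortho to oxygen and not at oxygen.

17 to 16 to 15 to 13 and 14, and 13 to 12: the enol O–Si bond, the enol-ether C=C bond (methanol added back), the bond from C3 to the one-carbon unit, and the first enol O–Si bond are cut in turn. The one-carbon unit must sit on the methylene carbon of 12, not on the methyl carbon, and base-mediated formylation of such methyl ketones favours the methyl group. The route therefore passes through the more substituted enol silane 13, whose regioselective formation is the demand on this branch.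

## Other disconnections considered

Alternative 1: The cut is at the two aryl–CH2 bonds of the prenyl groups, on C6 of ring A and on C3' of ring B. Both are traced to 1,1-dimethylallyl aryl ethers at O7 and O4' of an 8-bromo dihydroflavonol, (2R,3R)-8-bromo-3-hydroxy-7-[(2-methylbut-3-en-2-yl)oxy]-2-{4-[(2-methylbut-3-en-2-yl)oxy]phenyl}chroman-4-one A2.
- Forward key step: Eu(fod)3, a Lewis acid of trivalent europium, would promote two aromatic Claisen ([3,3]) shifts. The ring B ether can only reach C3' (or the equivalent C5'), the ring A ether only C6 because C8 is blocked, and tautomerisation would give (2R,3R)-8-bromo-3,7-dihydroxy-2-[4-hydroxy-3-(3-methylbut-2-enyl)phenyl]-6-(3-methylbut-2-enyl)chroman-4-one A1. The bromine must then be removed.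
- In its favour: this is the best-precedented way to make ortho-prenyl phenols. Both prenyl groups arrive in one late operation on a conventional dihydroflavonol, no ring is formed, C2 and C3 are untouched, and the conditions are neither strongly acidic nor basic.
- Against it here: the ring A regiochemistry rests on a blocking atom that must be put on C8 selectively and removed again in the presence of two prenyl alkenes, an aryl ketone and a benzylic C–O bond, which excludes hydrogenolysis. Each tertiary allyl ether needs a propargylation and a semi-hydrogenation. The enantiopure core needs its own asymmetric sequence, and the freshly formed ortho-prenyl phenols may close to chromans next to the Lewis acid on long heating.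
- Comparison: on mechanism the alternative is the better of the two, since its key step is a known pericyclic reaction while the chosen cycloaddition is untested on this dienophile. On structure the chosen plan is cleaner, because the position of the ring A prenyl group follows from the diene and needs no blocking group. On step economy the two are about equal.

Alternative 2: The cut is the aryl ether bond O1–C8a. The precursor is the open-chain diol (2R,3R)-1-[3-bromo-4-(methoxymethoxy)-5-(3-methylbut-2-enyl)phenyl]-2-(methoxymethoxy)-3-[4-(methoxymethoxy)-3-(3-methylbut-2-enyl)phenyl]propane-1,3-diol A4 (C1 carbinol either epimer), whose ring A carries hydrogen at the future C8a.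
- Forward key step: excess lithium 2,2,6,6-tetramethylpiperidide would deprotonate both hydroxyls, remove the hydrogen ortho to bromine and expel bromide to give the C8–C8a aryne. The tethered C2 alkoxide would add at C8a in a six-membered closure, the C7 alkoxy group polarising the aryne in the same sense, and protonation at C8 would give the 2,3-trans chromanol 3,7-bis(methoxymethoxy)-2-[4-(methoxymethoxy)-3-(3-methylbut-2-enyl)phenyl]-6-(3-methylbut-2-enyl)chroman-4-ol A3. Oxidation at C4 and deprotection would follow.
- In its favour: the ether bond is made without a phenol at C8a, C2 and C3 are set beforehand by acyclic aldol chemistry, the tether enforces the regiochemistry, and intramolecular capture of arynes by alkoxides is a known reaction class.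
- Against it here: the strong amide base meets two allylic-benzylic methylene groups and three acetal ethers that direct ortho-lithiation. The ring A bromide with its prenyl group needs its own regiocontrolled synthesis, so the C6 problem is only moved. The C4 oxidation level is lost and must be restored, and the final removal of three acetal groups needs acid in the presence of both ortho-prenyl phenols.
- Comparison: on mechanism the alternative is equal or somewhat better precedented. On structure it is weaker, since ring A must be assembled with its substituents beforehand and an extra carbinol centre is carried and then destroyed. On step economy it is weaker, with two steps after the key step and a longer way to A4.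

Alternative 3: The cut is the C3–C4 bond. The precursor is the racemic dialdehyde 2-{1-[4-(methoxymethoxy)-3-(3-methylbut-2-enyl)phenyl]-2-oxoethoxy}-4-(methoxymethoxy)-5-(3-methylbut-2-enyl)benzaldehyde A6.
- Forward key step: a chiral triazolylidene carbene would add to the ring A aldehyde, and the derived acyl anion equivalent would attack the aliphatic aldehyde in a six-membered crossed benzoin closure. Because the C2 centre of A6 epimerises quickly by enolisation, a dynamic kinetic resolution could deliver (2R,3R)-3-hydroxy-7-(methoxymethoxy)-2-[4-(methoxymethoxy)-3-(3-methylbut-2-enyl)phenyl]-6-(3-methylbut-2-enyl)chroman-4-one A5 as one trans isomer. One deprotection would follow.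
- In its favour: ring C, the ketone, the C3 hydroxyl and both stereocentres appear in one catalytic step at the right oxidation level, with no oxidant, halogen source or strong base after the prenyl groups are in place. On step economy after the key step it is the equal of the chosen plan, and overall it could be the better if A6 were easy to reach.
- Against it here: A6 is fragile, since an alpha-aryloxy arylacetaldehyde enolises, hydrates and loses aryloxide easily, and its preparation must distinguish two aldehydes. Which aldehyde becomes the acyl donor is not assured, and the 4-alkoxy-2-aryloxy benzaldehyde is a deactivated donor. The secondary ketol can scramble by retro-benzoin or enediol tautomerism under the basic conditions. The ring A aldehyde again needs a regioselective prenylation of a resorcinol unit.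
- Comparison: on structure the alternative handles the stereochemistry elegantly but not the ring A pattern, which the chosen plan settles by construction. On mechanism both key steps lie beyond close precedent, but the alternative must also control two stereocentres in that step, whereas the chosen key step creates none and leaves stereocontrol to established reactions.

Key step: step 11

Remarks on the chemistry (assumptions made in the design):
- tert-Butyldimethylsilyl ethers are used at O4' and O3 instead of acetal protecting groups: an aryl acetal ether would be at risk in the TFA-mediated ring closure of step 3, and its final removal would need protic acid next to two ortho-prenyl phenols, whereas silyl ethers leave with buffered fluoride.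
- The C3 oxygen is introduced after the hetero-Diels–Alder step and not carried in a 4-oxygenated diene, so the trans ketol forms directly; equilibrating a cis adduct is avoided because epimerisation at C3 and at C2 would lead to opposite enantiomers.
- The one-carbon unit of the diene is attached through the more substituted enol silane, because direct base-mediated formylation of a methyl ketone with a long alkyl chain favours the methyl carbon.
- The (S)-BINOL ligand in step 3 is assigned on the assumption that the BINOL–titanium catalyst directs the diene to the Si face of the aryl aldehyde, as in related additions to benzaldehyde; if the sense is opposite, (R)-BINOL is used.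

## Route

Step 1
Reactants: 1 4-hydroxybenzaldehyde; 2 1-bromo-3-methylbut-2-ene
Product: 3 4-hydroxy-3-(3-methylbut-2-enyl)benzaldehyde
Conditions: KOH (10% aq.), 0 °C to rt
Reagents that add atoms: none
Why: Ortho C-alkylation of a phenoxide in water, where hydrogen bonding to the oxygen shifts the ambident anion towards reaction at carbon; the para position is blocked by the formyl group, and the O-prenyl ether and dialkylated material are removed by chromatography.

Step 2
Reactants: 3 4-hydroxy-3-(3-methylbut-2-enyl)benzaldehyde
Product: 4 4-(tert-butyldimethylsilyloxy)-3-(3-methylbut-2-enyl)benzaldehyde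
Conditions: TBSCl, imidazole, DMF, rt
Reagents that add atoms: tert-butyldimethylsilyl chloride, CC(C)(C)[Si](C)(C)Cl
Why: Standard silylation of a phenol; the aryl silyl ether should survive TFA, amide base at low temperature, bromination and heat, and is removed at the end without acid.

Step 3
Reactants: 4 4-(tert-butyldimethylsilyloxy)-3-(3-methylbut-2-enyl)benzaldehyde; 5 (E)-1-methoxy-3-(trimethylsilyloxy)buta-1,3-diene
Product: 7 (2S)-2-[4-(tert-butyldimethylsilyloxy)-3-(3-methylbut-2-enyl)phenyl]-2,3-dihydro-4H-pyran-4-one, via Mukaiyama aldol adduct 6 (not isolated)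
Conditions: (S)-BINOL (20 mol %), Ti(OiPr)4 (10 mol %), 4 Å MS, Et2O, −20 °C; then TFA, CH2Cl2, 0 °C
Reagents that add atoms: none
Why: Catalytic enantioselective hetero-Diels–Alder reaction of the Mukaiyama aldol type: the chiral complex of tetravalent titanium activates the aldehyde, the CH2 terminus of 5 adds to give 6, and TFA closes the ring with loss of methanol. The C2 stereocentre is set by the catalyst, which shields one face of the bound aldehyde so that attack on the Si face gives the S configuration.

Step 4
Reactants: 7 (2S)-2-[4-(tert-butyldimethylsilyloxy)-3-(3-methylbut-2-enyl)phenyl]-2,3-dihydro-4H-pyran-4-one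
Product: 9 (2R,3R)-2-[4-(tert-butyldimethylsilyloxy)-3-(3-methylbut-2-enyl)phenyl]-3-hydroxy-2,3-dihydro-4H-pyran-4-one, via sodium dienolate 8 (not isolated)
Conditions: NaN(SiMe3)2, THF, −78 °C; 3-phenyl-2-(phenylsulfonyl)oxaziridine, −78 °C; then AcOH
Reagents that add atoms: 3-phenyl-2-(phenylsulfonyl)oxaziridine, O=S(=O)(c1ccccc1)N1OC1c1ccccc1
Why: Enolate hydroxylation with an N-sulfonyloxaziridine; only C3 carries enolisable hydrogen, and the oxidant does not epoxidise the prenyl alkene at −78 °C. The C3 stereocentre is set by the C2 aryl group, the oxidant approaching the enolate face anti to it, which also gives the more stable trans (diequatorial) ketol; the descriptor at C2 changes from S to R only because C3 now outranks the aryl group.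

Step 5
Reactants: 9 (2R,3R)-2-[4-(tert-butyldimethylsilyloxy)-3-(3-methylbut-2-enyl)phenyl]-3-hydroxy-2,3-dihydro-4H-pyran-4-one
Product: 10 (2R,3R)-3-(tert-butyldimethylsilyloxy)-2-[4-(tert-butyldimethylsilyloxy)-3-(3-methylbut-2-enyl)phenyl]-2,3-dihydro-4H-pyran-4-one
Conditions: TBSOTf, 2,6-lutidine, CH2Cl2, −78 °C
Reagents that add atoms: tert-butyldimethylsilyl trifluoromethanesulfonate, CC(C)(C)[Si](C)(C)OS(=O)(=O)C(F)(F)F
Why: Silylation of a hindered secondary alcohol with a silyl triflate and a weak hindered base; at −78 °C the hydroxyl reacts much faster than the ketone can be enol-silylated, so C3 is not disturbed.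

Step 6
Reactants: 10 (2R,3R)-3-(tert-butyldimethylsilyloxy)-2-[4-(tert-butyldimethylsilyloxy)-3-(3-methylbut-2-enyl)phenyl]-2,3-dihydro-4H-pyran-4-one
Product: 11 (2R,3R)-5-bromo-3-(tert-butyldimethylsilyloxy)-2-[4-(tert-butyldimethylsilyloxy)-3-(3-methylbut-2-enyl)phenyl]-2,3-dihydro-4H-pyran-4-one
Conditions: NBS (1.05 equiv), NaHCO3, CH2Cl2, 0 °C, dark
Reagents that add atoms: N-bromosuccinimide, O=C1CCC(=O)N1Br
Why: Electrophilic alpha-halogenation of a vinylogous ester: the enol-ether carbon C5 attacks bromine and loss of the C5 proton from the oxocarbenium ion restores the enone. In dry CH2Cl2 without a nucleophile, the isolated trisubstituted alkene and the silyl-capped ring B are expected to react more slowly.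

Step 7
Reactants: 12 6-methylhept-5-en-2-one
Product: 13 (2Z)-6-methyl-2-(trimethylsilyloxy)hepta-2,5-diene
Conditions: TMSCl, NaI, Et3N, MeCN, rt
Reagents that add atoms: chlorotrimethylsilane, C[Si](C)(C)Cl
Why: Enol silylation under equilibrating conditions (iodotrimethylsilane formed in the flask, amine base), which for methyl ketones favours the more substituted, Z-configured enol silane; its geometry is of no consequence later.

Step 8
Reactants: 13 (2Z)-6-methyl-2-(trimethylsilyloxy)hepta-2,5-diene; 14 trimethyl orthoformate
Product: 15 3-(dimethoxymethyl)-6-methylhept-5-en-2-one (racemic)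
Conditions: TMSOTf (5 mol %), CH2Cl2, −78 °C
Reagents that add atoms: none
Why: Mukaiyama-type addition of an enol silane to the dimethoxycarbenium ion generated from the orthoester by catalytic silyl triflate; the enol silane is far more nucleophilic than the prenyl alkene. The new C3 centre is racemic and is destroyed in step 9.

Step 9
Reactants: 15 3-(dimethoxymethyl)-6-methylhept-5-en-2-one
Product: 16 (3E)-3-(methoxymethylidene)-6-methylhept-5-en-2-one
Conditions: PPTS (5 mol %), toluene, 90 °C, 5 Å MS
Reagents that add atoms: none
Why: Acid-catalysed elimination of methanol from a beta-keto acetal (acetal ionisation, loss of the acidic C3 proton); it is reversible, so the E isomer with methoxy trans to acetyl should dominate, and the pyridinium acid is too weak to protonate the prenyl alkene.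

Step 10
Reactants: 16 (3E)-3-(methoxymethylidene)-6-methylhept-5-en-2-one
Product: 17 (1E)-1-methoxy-2-(3-methylbut-2-enyl)-3-(trimethylsilyloxy)buta-1,3-diene
Conditions: TMSOTf, Et3N, Et2O, 0 °C
Reagents that add atoms: trimethylsilyl trifluoromethanesulfonate, C[Si](C)(C)OS(=O)(=O)C(F)(F)F
Why: Enol silylation of a methyl ketone with silyl triflate and amine; the methyl group is the only enolisable position, so the 2-silyloxy diene forms without ambiguity and the E enol ether is carried over.

Step 11
Reactants: 11 (2R,3R)-5-bromo-3-(tert-butyldimethylsilyloxy)-2-[4-(tert-butyldimethylsilyloxy)-3-(3-methylbut-2-enyl)phenyl]-2,3-dihydro-4H-pyran-4-one; 17 (1E)-1-methoxy-2-(3-methylbut-2-enyl)-3-(trimethylsilyloxy)buta-1,3-diene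
Product: 20 (2R,3R)-3-(tert-butyldimethylsilyloxy)-2-[4-(tert-butyldimethylsilyloxy)-3-(3-methylbut-2-enyl)phenyl]-7-hydroxy-6-(3-methylbut-2-enyl)chroman-4-one, via cis-fused cycloadduct 18 (not isolated), via bromo enone 19 (not isolated)
Conditions: 17 (4 equiv), toluene, 120 °C, sealed tube; then 1 M HCl, THF, 0 °C; then DBU, CH2Cl2, 0 °C
Reagents that add atoms: none
Why: Proposed new method: the electron-rich diene 17 should add across the C5=C6 alkene of 11 in a concerted but asynchronous normal-demand Diels–Alder reaction, its CH2 terminus (largest HOMO coefficient) bonding first to the enol-ether beta carbon (future C8a) and its methoxy-bearing terminus to the brominated alpha carbon (future C4a), with the bromine lowering the LUMO of an otherwise sluggish vinylogous ester; the closest known reaction type is the Diels–Alder/aromatisation sequence of 2-halocycloalkenones and of 3-halo or 3-acyl chromones with 1-alkoxy-3-silyloxy dienes, which has not been shown on a 5-halo-2,3-dihydro-4H-pyran-4-one. Ring A closes as a six-membered carbocycle in a suprafacial [4+2] mode, or by a 6-endo-trig Michael closure of the bromo enolate if the second bond lags. Dilute acid then hydrolyses the enol silane of 18 and expels methanol from C5 to give enone 19, and DBU removes HBr across C4a–C8a, the only direction left once C5 is trigonal, after which tautomerisation gives the C7 phenol. The three new sp3 centres of 18 are all erased, so no stereocontrol is asked of the cycloaddition and its facial and endo/exo outcome does not matter. The selectivity needed is regiochemical (prenyl at C6, oxygen at C7) and is secured by the matched polarisation of the two partners; the reverse orientation would give the 6-hydroxy-7-prenyl isomer. C2 and C3 should survive because no strong base or Lewis acid is used, C3 already has the more stable trans arrangement, and once the C4a=C8a bond is restored O1 is an aryl ether oxygen that enolisation cannot expel. The prenyl alkenes are unactivated and should not compete as dienophiles, and the ortho-prenyl phenol appears only in the last, basic operation, after the acid treatment.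

Step 12
Reactants: 20 (2R,3R)-3-(tert-butyldimethylsilyloxy)-2-[4-(tert-butyldimethylsilyloxy)-3-(3-methylbut-2-enyl)phenyl]-7-hydroxy-6-(3-methylbut-2-enyl)chroman-4-one
Product: 21 lespeflorin B1, (2R,3R)-3,7-dihydroxy-2-[4-hydroxy-3-(3-methylbut-2-enyl)phenyl]-6-(3-methylbut-2-enyl)chroman-4-one
Conditions: HF·pyridine, pyridine, THF, 0 °C to rt
Reagents that add atoms: none
Why: Fluoride-induced cleavage of the aryl and the secondary alkyl silyl ether; the pyridine-buffered reagent is neither acidic enough to cyclise ortho-prenyl phenols nor basic enough to open ring C or epimerise C2 and C3.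

## Compound list

1 | 4-hydroxybenzaldehyde | O=Cc1ccc(O)cc1 | starting material
2 | 1-bromo-3-methylbut-2-ene | CC(C)=CCBr | starting material
3 | 4-hydroxy-3-(3-methylbut-2-enyl)benzaldehyde | CC(C)=CCc1cc(C=O)ccc1O | intermediate
4 | 4-(tert-butyldimethylsilyloxy)-3-(3-methylbut-2-enyl)benzaldehyde | CC(C)=CCc1cc(C=O)ccc1O[Si](C)(C)C(C)(C)C | intermediate
5 | (E)-1-methoxy-3-(trimethylsilyloxy)buta-1,3-diene | CO/C=C/C(=C)O[Si](C)(C)C | starting material
6 | (1E,5S)-5-[4-(tert-butyldimethylsilyloxy)-3-(3-methylbut-2-enyl)phenyl]-1-methoxy-5-(trimethylsilyloxy)pent-1-en-3-one | CO/C=C/C(=O)C[C@H](O[Si](C)(C)C)c1ccc(O[Si](C)(C)C(C)(C)C)c(CC=C(C)C)c1 | intermediate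
7 | (2S)-2-[4-(tert-butyldimethylsilyloxy)-3-(3-methylbut-2-enyl)phenyl]-2,3-dihydro-4H-pyran-4-one | CC(C)=CCc1cc([C@H]2OC=CC(=O)C2)ccc1O[Si](C)(C)C(C)(C)C | intermediate
8 | sodium (2S)-2-[4-(tert-butyldimethylsilyloxy)-3-(3-methylbut-2-enyl)phenyl]-2H-pyran-4-olate | CC(C)=CCc1cc([C@H]2OC=CC([O-])=C2)ccc1O[Si](C)(C)C(C)(C)C.[Na+] | intermediate
9 | (2R,3R)-2-[4-(tert-butyldimethylsilyloxy)-3-(3-methylbut-2-enyl)phenyl]-3-hydroxy-2,3-dihydro-4H-pyran-4-one | CC(C)=CCc1cc([C@H]2OC=CC(=O)[C@@H]2O)ccc1O[Si](C)(C)C(C)(C)C | intermediate
10 | (2R,3R)-3-(tert-butyldimethylsilyloxy)-2-[4-(tert-butyldimethylsilyloxy)-3-(3-methylbut-2-enyl)phenyl]-2,3-dihydro-4H-pyran-4-one | CC(C)=CCc1cc([C@H]2OC=CC(=O)[C@@H]2O[Si](C)(C)C(C)(C)C)ccc1O[Si](C)(C)C(C)(C)C | intermediate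
11 | (2R,3R)-5-bromo-3-(tert-butyldimethylsilyloxy)-2-[4-(tert-butyldimethylsilyloxy)-3-(3-methylbut-2-enyl)phenyl]-2,3-dihydro-4H-pyran-4-one | CC(C)=CCc1cc([C@H]2OC=C(Br)C(=O)[C@@H]2O[Si](C)(C)C(C)(C)C)ccc1O[Si](C)(C)C(C)(C)C | intermediate
12 | 6-methylhept-5-en-2-one | CC(=O)CCC=C(C)C | starting material
13 | (2Z)-6-methyl-2-(trimethylsilyloxy)hepta-2,5-diene | C[Si](C)(C)O/C(C)=C\CC=C(C)C | intermediate
14 | trimethyl orthoformate | COC(OC)OC | starting material
15 | 3-(dimethoxymethyl)-6-methylhept-5-en-2-one (racemic) | CC(=O)C(CC=C(C)C)C(OC)OC | intermediate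
16 | (3E)-3-(methoxymethylidene)-6-methylhept-5-en-2-one | CO/C=C(\CC=C(C)C)C(C)=O | intermediate
17 | (1E)-1-methoxy-2-(3-methylbut-2-enyl)-3-(trimethylsilyloxy)buta-1,3-diene | CO/C=C(/C(=C)O[Si](C)(C)C)CC=C(C)C | intermediate
18 | (2R,3R)-4a-bromo-3-(tert-butyldimethylsilyloxy)-2-[4-(tert-butyldimethylsilyloxy)-3-(3-methylbut-2-enyl)phenyl]-5-methoxy-6-(3-methylbut-2-enyl)-7-(trimethylsilyloxy)-2,3,4a,5,8,8a-hexahydro-4H-chromen-4-one (cis ring fusion; C4a, C5 and C8a transient and not defined) | CC(C)=CCc1cc([C@H]2OC3CC(O[Si](C)(C)C)=C(CC=C(C)C)C(OC)C3(Br)C(=O)[C@@H]2O[Si](C)(C)C(C)(C)C)ccc1O[Si](C)(C)C(C)(C)C | intermediate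
19 | (2R,3R)-4a-bromo-3-(tert-butyldimethylsilyloxy)-2-[4-(tert-butyldimethylsilyloxy)-3-(3-methylbut-2-enyl)phenyl]-6-(3-methylbut-2-enyl)-2,3,8,8a-tetrahydro-4H-chromene-4,7(4aH)-dione (C4a and C8a transient and not defined) | CC(C)=CCc1cc([C@H]2OC3CC(=O)C(CC=C(C)C)=CC3(Br)C(=O)[C@@H]2O[Si](C)(C)C(C)(C)C)ccc1O[Si](C)(C)C(C)(C)C | intermediate
20 | (2R,3R)-3-(tert-butyldimethylsilyloxy)-2-[4-(tert-butyldimethylsilyloxy)-3-(3-methylbut-2-enyl)phenyl]-7-hydroxy-6-(3-methylbut-2-enyl)chroman-4-one | CC(C)=CCc1cc([C@H]2Oc3cc(O)c(CC=C(C)C)cc3C(=O)[C@@H]2O[Si](C)(C)C(C)(C)C)ccc1O[Si](C)(C)C(C)(C)C | intermediate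
21 | lespeflorin B1, (2R,3R)-3,7-dihydroxy-2-[4-hydroxy-3-(3-methylbut-2-enyl)phenyl]-6-(3-methylbut-2-enyl)chroman-4-one | CC(C)=CCc1cc([C@H]2Oc3cc(O)c(CC=C(C)C)cc3C(=O)[C@@H]2O)ccc1O | target

## Step count and least certain steps

Total: 12 steps. Longest linear sequence: 8 steps (steps 1 to 6, 11 and 12); the diene branch (steps 7 to 10) has 4 steps.

Step 11 (key step). The cycloaddition may be too slow: the push–pull alkene is a poor dienophile and its alpha carbon is hindered, so thermal decomposition or adventitious hydrolysis of the diene can outrun ring formation. Loss of HBr in the wrong direction is a second risk if the acid and base treatments do not proceed in the intended order. The fallback gives up the late benzannulation and uses the established chalcone epoxide route, setting out from 3 and returning at 21.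
- Compound 3 is protected (MOMCl, i-Pr2NEt, CH2Cl2) as 4-(methoxymethoxy)-3-(3-methylbut-2-enyl)benzaldehyde F1.
- Commercial 2,4-dihydroxyacetophenone is C-prenylated (2-methylbut-3-en-2-ol, BF3·OEt2, dioxane, with separation from the 3-prenyl isomer) to 1-[2,4-dihydroxy-5-(3-methylbut-2-enyl)phenyl]ethanone F2, and protected (MOMCl, NaH, DMF) as 1-[2,4-bis(methoxymethoxy)-5-(3-methylbut-2-enyl)phenyl]ethanone F3.
- Claisen–Schmidt condensation of F1 with F3 (KOH, EtOH) gives (E)-1-[2,4-bis(methoxymethoxy)-5-(3-methylbut-2-enyl)phenyl]-3-[4-(methoxymethoxy)-3-(3-methylbut-2-enyl)phenyl]prop-2-en-1-one F4.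
- Juliá–Colonna epoxidation (poly-L-leucine, urea–H2O2, DBU, THF), which attacks only the enone, gives [2,4-bis(methoxymethoxy)-5-(3-methylbut-2-enyl)phenyl]{(2R,3S)-3-[4-(methoxymethoxy)-3-(3-methylbut-2-enyl)phenyl]oxiran-2-yl}methanone F5.
- HCl in MeOH at 40 °C removes the three acetal groups, and the freed 2'-phenol opens the epoxide at the benzylic carbon with inversion to give 21.
- This route brings back the ring A prenylation problem and the acidic last step, which is why it is only the fallback.

Step 6. Bromination may not stay at C5: bromonium formation or allylic bromination at the prenyl alkene, or substitution on ring B, can compete because the vinylogous ester is only moderately nucleophilic. The fallback sets out from 10 and returns at 20.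
- Iodine and pyridine in CH2Cl2 at rt, conditions under which iodonium formation at an isolated alkene is reversible and unproductive, give (2R,3R)-3-(tert-butyldimethylsilyloxy)-2-[4-(tert-butyldimethylsilyloxy)-3-(3-methylbut-2-enyl)phenyl]-5-iodo-2,3-dihydro-4H-pyran-4-one F6.
- F6 is carried through the operations of step 11 with 17, by way of the iodo cycloadduct (2R,3R)-3-(tert-butyldimethylsilyloxy)-2-[4-(tert-butyldimethylsilyloxy)-3-(3-methylbut-2-enyl)phenyl]-4a-iodo-5-methoxy-6-(3-methylbut-2-enyl)-7-(trimethylsilyloxy)-2,3,4a,5,8,8a-hexahydro-4H-chromen-4-one F7 and the iodo enone (2R,3R)-3-(tert-butyldimethylsilyloxy)-2-[4-(tert-butyldimethylsilyloxy)-3-(3-methylbut-2-enyl)phenyl]-4a-iodo-6-(3-methylbut-2-enyl)-2,3,8,8a-tetrahydro-4H-chromene-4,7(4aH)-dione F8. HI is lost in place of HBr.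

Step 4. The dienolate may open ring C by reversible beta-elimination of O1, which would erode the C2 configuration, and the oxidant may approach with poor facial selectivity; addition of the enolate to the sulfonimine by-product is a further loss. The fallback is a Rubottom oxidation that avoids a long-lived free enolate, setting out from 7 and returning at 10, and it saves step 5.
- Deprotonation with LiN(SiMe3)2 in the presence of TBSCl (THF, −78 °C, internal quench) gives tert-butyl({(2S)-2-[4-(tert-butyldimethylsilyloxy)-3-(3-methylbut-2-enyl)phenyl]-2H-pyran-4-yl}oxy)dimethylsilane F9.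
- One equivalent of dimethyldioxirane (acetone/CH2Cl2, −78 °C) should epoxidise the electron-rich silyloxy diene faster than the prenyl alkene, on the face anti to the aryl group, to give 2-[4-(tert-butyldimethylsilyloxy)-3-(3-methylbut-2-enyl)phenyl]-6-(tert-butyldimethylsilyloxy)-3,7-dioxabicyclo[4.1.0]hept-4-ene F10 (oxirane oxygen trans to the aryl group).
- On warming with a trace of PPTS, F10 rearranges by 1,4-silyl migration to 10.

Step 7. Enol silylation may not be regioselective enough, and the terminal enol silane would lead, through steps 8 to 10, to a regioisomeric diene and finally to a misplaced prenyl group. The fallback sets out from 12 and returns at 16.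
- Soft enolisation with TiCl4 and Et3N in the presence of methyl formate (CH2Cl2, −10 °C), a titanium-mediated crossed Claisen condensation expected to engage the more substituted alpha carbon, gives (3Z)-3-(hydroxymethylidene)-6-methylhept-5-en-2-one F11.
- O-Methylation (Me2SO4, K2CO3, acetone) gives 16.

Step 1. O-Alkylation and double alkylation of the phenoxide may dominate over ortho C-alkylation, leaving little 3. The fallback replaces phenoxide alkylation by cross-coupling, setting out from 1 and returning at 4.
- Bromination (Br2, AcOH) gives 3-bromo-4-hydroxybenzaldehyde F12.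
- Silylation (TBSCl, imidazole, DMF) gives 3-bromo-4-(tert-butyldimethylsilyloxy)benzaldehyde F13.
- Stille coupling with tributyl(3-methylbut-2-enyl)stannane (Pd(PPh3)4, a complex of zerovalent palladium, DMF, 90 °C) gives 4.

## Further compounds

F1 | step 11 | 4-(methoxymethoxy)-3-(3-methylbut-2-enyl)benzaldehyde | COCOc1ccc(C=O)cc1CC=C(C)C
F2 | step 11 | 1-[2,4-dihydroxy-5-(3-methylbut-2-enyl)phenyl]ethanone | CC(=O)c1cc(CC=C(C)C)c(O)cc1O
F3 | step 11 | 1-[2,4-bis(methoxymethoxy)-5-(3-methylbut-2-enyl)phenyl]ethanone | COCOc1cc(OCOC)c(cc1CC=C(C)C)C(C)=O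
F4 | step 11 | (E)-1-[2,4-bis(methoxymethoxy)-5-(3-methylbut-2-enyl)phenyl]-3-[4-(methoxymethoxy)-3-(3-methylbut-2-enyl)phenyl]prop-2-en-1-one | COCOc1cc(OCOC)c(cc1CC=C(C)C)C(=O)/C=C/c2ccc(OCOC)c(CC=C(C)C)c2
F5 | step 11 | [2,4-bis(methoxymethoxy)-5-(3-methylbut-2-enyl)phenyl]{(2R,3S)-3-[4-(methoxymethoxy)-3-(3-methylbut-2-enyl)phenyl]oxiran-2-yl}methanone | COCOc1cc(OCOC)c(cc1CC=C(C)C)C(=O)[C@@H]2O[C@H]2c3ccc(OCOC)c(CC=C(C)C)c3
F6 | step 6 | (2R,3R)-3-(tert-butyldimethylsilyloxy)-2-[4-(tert-butyldimethylsilyloxy)-3-(3-methylbut-2-enyl)phenyl]-5-iodo-2,3-dihydro-4H-pyran-4-one | CC(C)=CCc1cc([C@H]2OC=C(I)C(=O)[C@@H]2O[Si](C)(C)C(C)(C)C)ccc1O[Si](C)(C)C(C)(C)C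
F7 | step 6 | (2R,3R)-3-(tert-butyldimethylsilyloxy)-2-[4-(tert-butyldimethylsilyloxy)-3-(3-methylbut-2-enyl)phenyl]-4a-iodo-5-methoxy-6-(3-methylbut-2-enyl)-7-(trimethylsilyloxy)-2,3,4a,5,8,8a-hexahydro-4H-chromen-4-one | CC(C)=CCc1cc([C@H]2OC3CC(O[Si](C)(C)C)=C(CC=C(C)C)C(OC)C3(I)C(=O)[C@@H]2O[Si](C)(C)C(C)(C)C)ccc1O[Si](C)(C)C(C)(C)C
F8 | step 6 | (2R,3R)-3-(tert-butyldimethylsilyloxy)-2-[4-(tert-butyldimethylsilyloxy)-3-(3-methylbut-2-enyl)phenyl]-4a-iodo-6-(3-methylbut-2-enyl)-2,3,8,8a-tetrahydro-4H-chromene-4,7(4aH)-dione | CC(C)=CCc1cc([C@H]2OC3CC(=O)C(CC=C(C)C)=CC3(I)C(=O)[C@@H]2O[Si](C)(C)C(C)(C)C)ccc1O[Si](C)(C)C(C)(C)C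
F9 | step 4 | tert-butyl({(2S)-2-[4-(tert-butyldimethylsilyloxy)-3-(3-methylbut-2-enyl)phenyl]-2H-pyran-4-yl}oxy)dimethylsilane | CC(C)=CCc1cc([C@H]2OC=CC(O[Si](C)(C)C(C)(C)C)=C2)ccc1O[Si](C)(C)C(C)(C)C
F10 | step 4 | 2-[4-(tert-butyldimethylsilyloxy)-3-(3-methylbut-2-enyl)phenyl]-6-(tert-butyldimethylsilyloxy)-3,7-dioxabicyclo[4.1.0]hept-4-ene (oxirane oxygen trans to the aryl group) | CC(C)=CCc1cc([C@H]2OC=C[C@]3(O[Si](C)(C)C(C)(C)C)O[C@H]23)ccc1O[Si](C)(C)C(C)(C)C
F11 | step 7 | (3Z)-3-(hydroxymethylidene)-6-methylhept-5-en-2-one | CC(=O)/C(CC=C(C)C)=C\O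
F12 | step 1 | 3-bromo-4-hydroxybenzaldehyde | O=Cc1ccc(O)c(Br)c1
F13 | step 1 | 3-bromo-4-(tert-butyldimethylsilyloxy)benzaldehyde | CC(C)(C)[Si](C)(C)Oc1ccc(C=O)cc1Br
A1 | alternative 1 | (2R,3R)-8-bromo-3,7-dihydroxy-2-[4-hydroxy-3-(3-methylbut-2-enyl)phenyl]-6-(3-methylbut-2-enyl)chroman-4-one | CC(C)=CCc1cc([C@H]2Oc3c(Br)c(O)c(CC=C(C)C)cc3C(=O)[C@@H]2O)ccc1O
A2 | alternative 1 | (2R,3R)-8-bromo-3-hydroxy-7-[(2-methylbut-3-en-2-yl)oxy]-2-{4-[(2-methylbut-3-en-2-yl)oxy]phenyl}chroman-4-one | C=CC(C)(C)Oc1ccc([C@H]2Oc3c(Br)c(OC(C)(C)C=C)ccc3C(=O)[C@@H]2O)cc1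
A3 | alternative 2 | 2,3-trans-3,7-bis(methoxymethoxy)-2-[4-(methoxymethoxy)-3-(3-methylbut-2-enyl)phenyl]-6-(3-methylbut-2-enyl)chroman-4-ol (C4 carbinol either epimer) | CC(C)=CCc1cc([C@H]2Oc3cc(OCOC)c(CC=C(C)C)cc3C(O)[C@@H]2OCOC)ccc1OCOC
A4 | alternative 2 | (2R,3R)-1-[3-bromo-4-(methoxymethoxy)-5-(3-methylbut-2-enyl)phenyl]-2-(methoxymethoxy)-3-[4-(methoxymethoxy)-3-(3-methylbut-2-enyl)phenyl]propane-1,3-diol (C1 carbinol either epimer) | CC(C)=CCc1cc([C@@H](O)[C@@H](OCOC)C(O)c2cc(Br)c(OCOC)c(CC=C(C)C)c2)ccc1OCOC
A5 | alternative 3 | (2R,3R)-3-hydroxy-7-(methoxymethoxy)-2-[4-(methoxymethoxy)-3-(3-methylbut-2-enyl)phenyl]-6-(3-methylbut-2-enyl)chroman-4-one | CC(C)=CCc1cc([C@H]2Oc3cc(OCOC)c(CC=C(C)C)cc3C(=O)[C@@H]2O)ccc1OCOC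
A6 | alternative 3 | 2-{1-[4-(methoxymethoxy)-3-(3-methylbut-2-enyl)phenyl]-2-oxoethoxy}-4-(methoxymethoxy)-5-(3-methylbut-2-enyl)benzaldehyde (racemic) | CC(C)=CCc1cc(C(C=O)Oc2cc(OCOC)c(CC=C(C)C)cc2C=O)ccc1OCOC
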